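**Remark (assumption):** the SMILES defines no configuration at the two indole–arene axes, so the target is treated as achiral with freely rotating axes. Quinone 8 is made rather than bought.

## The problem

- The target is a 1,4-bis(indol-3-yl)benzene. Its central benzene ring (ring C) is fully substituted: C1 carries a 5-methoxyindol-3-yl group (indole A), C4 a 5-hydroxyindol-3-yl group (indole B), and C2, C3, C5 and C6 each carry a methoxy group.
- There is no stereocentre, so the difficulty lies in connectivity and differentiation.
- Each of the two aryl–aryl bonds is flanked by two ortho-methoxy groups on ring C and joins two electron-rich partners. This is the least favourable case for a cross-coupling.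
- Indoles A and B differ only at C5 (OMe against OH), and C1 and C4 of ring C are equivalent. Any symmetric core must therefore be desymmetrized, or statistical mixtures result.
- The free 5-hydroxyindole is easily oxidized, especially as its phenoxide. The indole N–H groups and the electron-rich rings rule out strong oxidants, strong acid over long times and hot aerobic base.
- The enabling feature: C1 and C4 of ring C are para, and the other four ring carbons all bear oxygen. This is the atom pattern of 2,3,5,6-tetramethoxy-1,4-benzoquinone (8), whose two carbonyl carbons are C1 and C4. Both aryl–aryl bonds can therefore be made as carbonyl additions of indole C3 nucleophiles, and the ring aromatized afterwards.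

## Retrosynthesis

**15 to 14.** Two N–Si bonds and one O–Si bond are cut. The only difference between the two indoles is carried as a silyl ether, and the N-silyl groups are those needed earlier to make C3 the metalated position. One fluoride treatment at the end removes all three, so no separate phenol deprotection is needed. Protected arene 14 has the full skeleton and is robust.

**14 to 13.** Ring C is taken back from the arene to a cyclohexa-2,5-diene by placing hydroxyl groups on C1 and C4, giving diol 13. This turns the two hindered biaryl bonds into bonds to carbinol carbons. The forward reaction is a reductive aromatization by a divalent tin reductant in acid. Cis- and trans-13 give the same arene, so no stereocontrol is needed.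

**13 to 8 + 9 + 11 (through 10 and 12).** Both C(ring C)–C3(indole) bonds are cut, which splits 13 into quinone 8 and the two indol-3-yllithiums 9 and 11.
- Against cutting the same bonds at the arene level, this cut uses the native polarity of both partners: nucleophilic indole C3, electrophilic quinone carbonyl.
- It also desymmetrizes itself. After the first addition the remaining carbonyl in 10 is a deactivated dienone, so 9 and 11 can be introduced one after the other in one flask.
- The precursors are much simpler: a ten-carbon symmetric quinone that holds every atom of ring C and all four methoxy groups, and two monocyclic-indole halides.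
- The forward reaction must give carbonyl addition, not attack at the methoxy-bearing carbons or electron transfer.

**9 to 3 to 2 to 1, and 11 to 6 to 5 to 4.** Each C–Li bond comes from a C–Br bond by halogen–metal exchange, each C–Br bond from C3–H by electrophilic bromination, and the silyl groups from N–H and O–H. Indoles 1 and 4 are commercial and already contain both heterocycles with the C5 oxygen in place.

**8 to 7.** The four C–OMe bonds are cut back to the C–Cl bonds of chloranil (7). Each is a vinylogous acid chloride, replaced by methoxide through addition–elimination.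

## Roads not taken

**Alternative 1:** the most obvious cut, both biaryl bonds on an intact aromatic core. 1,4-Dibromo-2,3,5,6-tetramethoxybenzene A1 would be coupled twice (Suzuki–Miyaura) with indol-3-yl boronate A2 and its 5-silyloxy analogue, through monobromide A3.
- The two C–Br bonds of A1 are equivalent, and the first coupling hardly changes the reactivity of the second. A mixture of A1, A3 and twofold-coupled products is expected.
- Each C–Br bond sits between two ortho-methoxy groups on an electron-rich ring, so oxidative addition is slow.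
- Indol-3-yl boronates such as A2 protodeboronate readily.
- The chosen plan has the differentiation built in, since the first addition switches off the second carbonyl.

**Alternative 2:** the quinone as conjugate acceptor. Indole 1 would add under acid to 2,5-dichloro-1,4-benzoquinone A4, and reoxidation would give A5. A second addition with an O-protected form of 4, hydrolysis of both C–Cl bonds to dihydroxyquinone A6, reduction to tetrol A7 and fourfold O-methylation would follow.
- Ring C changes oxidation level several times after the C–C bonds are made, twice by a high-potential oxidant in the presence of electron-rich 5-oxygenated indoles.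
- Tetrol A7 is very air-sensitive, and its methylation must distinguish four hindered O–H groups from two N–H groups.
- The sequence is roughly twice as long. In the chosen plan the four methoxy groups arrive with 8 and ring C changes oxidation level once.

**Alternative 3:** ring C kept, both indole rings built on it. Twofold Larock heteroannulation of bis(silylalkyne) A8 with two differently 4-oxygenated 2-iodoanilines would give bis(2-silylindole) A9, followed by protodesilylation.
- The two alkynes of A8 are equivalent and electronically isolated, so the two anilines cannot be introduced selectively.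
- The Larock regiochemistry needs the silyl group, not the very bulky di-ortho-methoxyaryl group, to end up at C2. This is not assured.
- A8 itself needs several steps, and commercial indoles 1 and 4 go unused.

Key step: step 6

## Route

Step 1
Reactants: 1 5-methoxy-1H-indole
Product: 2 5-methoxy-1-(triisopropylsilyl)-1H-indole
Conditions: NaH, TIPSCl, THF, 0 °C to rt
Reagents that add atoms: triisopropylsilyl chloride (TIPSCl), CC(C)[Si](Cl)(C(C)C)C(C)C
Why: N-silylation of the indolyl anion; the bulky N-silyl group shields C2 and later keeps lithium at C3.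

Step 2
Reactants: 2 5-methoxy-1-(triisopropylsilyl)-1H-indole
Product: 3 3-bromo-5-methoxy-1-(triisopropylsilyl)-1H-indole
Conditions: NBS (1.0 equiv), THF, −78 °C to rt
Reagents that add atoms: N-bromosuccinimide (NBS), O=C1CCC(=O)N1Br
Why: Electrophilic aromatic bromination at C3, the most nucleophilic position of an N-silylindole; low temperature and one equivalent should avoid attack on the methoxy-activated benzo ring.

Step 3
Reactants: 4 1H-indol-5-ol
Product: 5 1-(triisopropylsilyl)-5-[(triisopropylsilyl)oxy]-1H-indole
Conditions: NaH (2.4 equiv), TIPSCl (2.3 equiv), THF–DMF, 0 °C to rt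
Reagents that add atoms: triisopropylsilyl chloride (TIPSCl), CC(C)[Si](Cl)(C(C)C)C(C)C
Why: Phenoxide and indolyl anion are both silylated in one operation (O- and N-silylation); the aryl silyl ether is the masked form of the one hydroxyl that distinguishes indole B.

Step 4
Reactants: 5 1-(triisopropylsilyl)-5-[(triisopropylsilyl)oxy]-1H-indole
Product: 6 3-bromo-1-(triisopropylsilyl)-5-[(triisopropylsilyl)oxy]-1H-indole
Conditions: NBS (1.0 equiv), THF, −78 °C
Reagents that add atoms: N-bromosuccinimide (NBS), O=C1CCC(=O)N1Br
Why: Electrophilic aromatic bromination at C3 as in step 2; C2 is shielded by the N-silyl group.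

Step 5
Reactants: 7 chloranil (2,3,5,6-tetrachloro-1,4-benzoquinone)
Product: 8 2,3,5,6-tetramethoxy-1,4-benzoquinone
Conditions: NaOMe (excess), MeOH, reflux
Reagents that add atoms: sodium methoxide, C[O-].[Na+]
Why: Fourfold addition–elimination (vinylogous acyl substitution); each C–Cl of the quinone is a vinylogous acid chloride and is replaced by methoxide.

Step 6
Reactants: 8 2,3,5,6-tetramethoxy-1,4-benzoquinone; 3 3-bromo-5-methoxy-1-(triisopropylsilyl)-1H-indole; 6 3-bromo-1-(triisopropylsilyl)-5-[(triisopropylsilyl)oxy]-1H-indole
Product: 13 1-[5-methoxy-1-(triisopropylsilyl)indol-3-yl]-4-{1-(triisopropylsilyl)-5-[(triisopropylsilyl)oxy]indol-3-yl}-2,3,5,6-tetramethoxycyclohexa-2,5-diene-1,4-diol (cis/trans mixture), via indol-3-yllithium 9 (not isolated), via lithium dienone alkoxide 10 (not isolated), via indol-3-yllithium 11 (not isolated), via dilithium dialkoxide 12 (not isolated)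
Conditions: 3, t-BuLi (2.0 equiv), THF, −78 °C, then cannulate into 8 (1.05 equiv), THF, −78 °C; then 11 [from 6 (1.6 equiv), t-BuLi (3.2 equiv), THF, −78 °C], −78 to −20 °C; aq NH4Cl
Reagents that add atoms: none
Why: Bromine–lithium exchange gives 9, which stays lithiated at C3 because the bulky N-silyl group blocks migration to C2; 9 adds 1,2 to one of the two equivalent carbonyl groups of 8 to give alkoxide 10. In 10 the remaining carbonyl is a cross-conjugated dienone whose two β-carbons carry methoxy groups (a doubly vinylogous ester) and which faces a lithium alkoxide across the ring, so it is far less electrophilic than the carbonyls of 8; the first aryllithium should therefore be consumed by 8 before it attacks 10, which allows the unsymmetrical adduct to be made in one flask without a statistical mixture. The second aryllithium 11, used in excess, then adds 1,2 to this vinylogous ester carbonyl on warming, as organolithiums do in the first stage of a Stork–Danheiser sequence, to give dialkoxide 12 and after protonation diol 13. The closest known reaction type is the sequential twofold addition of organolithium reagents to quinones that precedes reductive aromatization in syntheses of diaryl- and dialkynylacenes and of cycloparaphenylene precursors. No ring is closed. The two new quaternary carbinol carbons (C1 and C4 of ring C) are not controlled and need not be, since cis- and trans-13 both lose these centres in step 7. The selectivities needed are carbonyl addition over addition–elimination at the methoxy-bearing carbons, favoured by a hard aryllithium at −78 °C and lithium chelation by the α-methoxy groups, and carbonyl addition over single-electron reduction of the quinone, favoured by the four donor methoxy groups that make 8 a weak oxidant.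

Step 7
Reactants: 13 1-[5-methoxy-1-(triisopropylsilyl)indol-3-yl]-4-{1-(triisopropylsilyl)-5-[(triisopropylsilyl)oxy]indol-3-yl}-2,3,5,6-tetramethoxycyclohexa-2,5-diene-1,4-diol
Product: 14 5-methoxy-3-[2,3,5,6-tetramethoxy-4-{1-(triisopropylsilyl)-5-[(triisopropylsilyl)oxy]-1H-indol-3-yl}phenyl]-1-(triisopropylsilyl)-1H-indole
Conditions: SnCl2·2H2O (2.5 equiv), conc. HCl (5 equiv) premixed (H2SnCl4), THF, 0 °C to rt
Reagents that add atoms: none
Why: Reductive aromatization of a cyclohexa-2,5-diene-1,4-diol: acid ionizes one tertiary carbinol to a cation stabilized by the indolyl and methoxy groups, divalent tin supplies two electrons, and loss of the second hydroxyl gives the arene. Both diastereomers of 13 converge, and any early loss of an N-silyl group is harmless because step 8 removes all silyl groups.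

Step 8
Reactants: 14 5-methoxy-3-[2,3,5,6-tetramethoxy-4-{1-(triisopropylsilyl)-5-[(triisopropylsilyl)oxy]-1H-indol-3-yl}phenyl]-1-(triisopropylsilyl)-1H-indole
Product: 15 3-[4-(5-methoxy-1H-indol-3-yl)-2,3,5,6-tetramethoxyphenyl]-1H-indol-5-ol
Conditions: TBAF (3.5 equiv), AcOH (3.5 equiv), THF, 0 °C to rt, under argon
Reagents that add atoms: none
Why: Fluoride cleaves both N–Si bonds and the aryl O–Si bond in one global desilylation; the acetic acid buffer and argon keep the 5-hydroxyindole from standing as an oxidizable phenoxide.

## Compound list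

1 | 5-methoxy-1H-indole | COc1ccc2[nH]ccc2c1 | starting material
2 | 5-methoxy-1-(triisopropylsilyl)-1H-indole | COc1ccc2c(c1)ccn2[Si](C(C)C)(C(C)C)C(C)C | intermediate
3 | 3-bromo-5-methoxy-1-(triisopropylsilyl)-1H-indole | COc1ccc2c(c1)c(Br)cn2[Si](C(C)C)(C(C)C)C(C)C | intermediate
4 | 1H-indol-5-ol (5-hydroxyindole) | Oc1ccc2[nH]ccc2c1 | starting material
5 | 1-(triisopropylsilyl)-5-[(triisopropylsilyl)oxy]-1H-indole | CC(C)[Si](Oc1ccc2c(c1)ccn2[Si](C(C)C)(C(C)C)C(C)C)(C(C)C)C(C)C | intermediate
6 | 3-bromo-1-(triisopropylsilyl)-5-[(triisopropylsilyl)oxy]-1H-indole | CC(C)[Si](Oc1ccc2c(c1)c(Br)cn2[Si](C(C)C)(C(C)C)C(C)C)(C(C)C)C(C)C | intermediate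
7 | chloranil (2,3,5,6-tetrachloro-1,4-benzoquinone) | O=C1C(Cl)=C(Cl)C(=O)C(Cl)=C1Cl | starting material
8 | 2,3,5,6-tetramethoxy-1,4-benzoquinone | COC1=C(OC)C(=O)C(OC)=C(OC)C1=O | intermediate
9 | [5-methoxy-1-(triisopropylsilyl)-1H-indol-3-yl]lithium | COc1ccc2c(c1)c([Li])cn2[Si](C(C)C)(C(C)C)C(C)C | intermediate (not isolated)
10 | lithium 1-[5-methoxy-1-(triisopropylsilyl)indol-3-yl]-2,3,5,6-tetramethoxy-4-oxocyclohexa-2,5-dien-1-olate | [Li+].[O-]C1(c2cn([Si](C(C)C)(C(C)C)C(C)C)c3ccc(OC)cc23)C(OC)=C(OC)C(=O)C(OC)=C1OC | intermediate (not isolated)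
11 | {1-(triisopropylsilyl)-5-[(triisopropylsilyl)oxy]-1H-indol-3-yl}lithium | CC(C)[Si](Oc1ccc2c(c1)c([Li])cn2[Si](C(C)C)(C(C)C)C(C)C)(C(C)C)C(C)C | intermediate (not isolated)
12 | dilithium 1-[5-methoxy-1-(triisopropylsilyl)indol-3-yl]-4-{1-(triisopropylsilyl)-5-[(triisopropylsilyl)oxy]indol-3-yl}-2,3,5,6-tetramethoxycyclohexa-2,5-diene-1,4-diolate (cis/trans mixture) | [Li+].[Li+].[O-]C1(c2cn([Si](C(C)C)(C(C)C)C(C)C)c3ccc(OC)cc23)C(OC)=C(OC)C([O-])(c2cn([Si](C(C)C)(C(C)C)C(C)C)c3ccc(O[Si](C(C)C)(C(C)C)C(C)C)cc23)C(OC)=C1OC | intermediate (not isolated)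
13 | 1-[5-methoxy-1-(triisopropylsilyl)indol-3-yl]-4-{1-(triisopropylsilyl)-5-[(triisopropylsilyl)oxy]indol-3-yl}-2,3,5,6-tetramethoxycyclohexa-2,5-diene-1,4-diol (cis/trans mixture, no configuration assigned) | OC1(c2cn([Si](C(C)C)(C(C)C)C(C)C)c3ccc(OC)cc23)C(OC)=C(OC)C(O)(c2cn([Si](C(C)C)(C(C)C)C(C)C)c3ccc(O[Si](C(C)C)(C(C)C)C(C)C)cc23)C(OC)=C1OC | intermediate
14 | 5-methoxy-3-[2,3,5,6-tetramethoxy-4-{1-(triisopropylsilyl)-5-[(triisopropylsilyl)oxy]-1H-indol-3-yl}phenyl]-1-(triisopropylsilyl)-1H-indole | COc1ccc2c(c1)c(cn2[Si](C(C)C)(C(C)C)C(C)C)-c1c(OC)c(OC)c(c(OC)c1OC)-c1cn([Si](C(C)C)(C(C)C)C(C)C)c2ccc(O[Si](C(C)C)(C(C)C)C(C)C)cc12 | intermediate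
15 | 3-[4-(5-methoxy-1H-indol-3-yl)-2,3,5,6-tetramethoxyphenyl]-1H-indol-5-ol | COc1ccc2[nH]cc(-c3c(OC)c(OC)c(-c4c[nH]c5ccc(O)cc45)c(OC)c3OC)c2c1 | target

## Step count and risk

Total steps: 8. Longest linear sequence: 5 steps (steps 1, 2, 6, 7, 8 or steps 3, 4, 6, 7, 8).

**Step 6 (key step).**
- What may go wrong: the second carbonyl addition may stall, because the dienone of 10 is deactivated by two β-methoxy groups and a facing alkoxide. Attack at a methoxy-bearing carbon with loss of methoxide, or electron transfer from the aryllithium to the quinone, may also take over from carbonyl addition. A Lewis-acidic additive such as LaCl3·2LiCl would be tried first.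
- Fallback: the route is left at 10 and the second biaryl bond is made by cross-coupling on an already aromatic ring. Quenching after the first addition should give the quinol 4-hydroxy-4-[5-methoxy-1-(triisopropylsilyl)indol-3-yl]-2,3,5,6-tetramethoxycyclohexa-2,5-dien-1-one F1. Zinc dust in acetic acid should reduce this p-quinol to the phenol 4-[5-methoxy-1-(triisopropylsilyl)indol-3-yl]-2,3,5,6-tetramethoxyphenol F2. Triflic anhydride and pyridine should convert it into the aryl triflate 4-[5-methoxy-1-(triisopropylsilyl)indol-3-yl]-2,3,5,6-tetramethoxyphenyl trifluoromethanesulfonate F3. Negishi coupling of F3 with {1-(triisopropylsilyl)-5-[(triisopropylsilyl)oxy]indol-3-yl}zinc chloride F4 (from 11 and ZnCl2) under Pd2(dba)3/SPhos (zerovalent palladium) returns to the route at 14.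

**Step 7.**
- What may go wrong: the cation formed on ionization of a carbinol may be captured by water with loss of methanol (enol ether hydrolysis in the Stork–Danheiser sense), or may undergo a 1,2-aryl shift, before divalent tin reduces it. Acid may also remove N-silyl groups early.
- Fallback: from 13, NaH and MeI should give the bis(methyl ether) 1,2,3,4,5,6-hexamethoxy-1-[5-methoxy-1-(triisopropylsilyl)indol-3-yl]-4-{1-(triisopropylsilyl)-5-[(triisopropylsilyl)oxy]indol-3-yl}cyclohexa-2,5-diene F5. Sodium naphthalenide in THF at −78 °C then expels the two tertiary methoxides by electron transfer, without acid or cation, as in the aromatization of cycloparaphenylene precursors. This returns to the route at 14.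

**Step 5.**
- What may go wrong: substitution may stop at the dichlorodimethoxy stage, because the first two methoxy groups deactivate the remaining vinylogous acid chlorides, or methoxide may add reversibly to a carbonyl and divert material.
- Fallback: this one does not set out from a numbered compound. Commercial tetrahydroxy-1,4-benzoquinone takes the place of 7 and is O-methylated four times (MeI, Ag2O, or trimethylsilyldiazomethane in methanol), rejoining the route at 8. It makes no compound outside the compound list (F0).

## Further compounds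

F1 | step 6 | 4-hydroxy-4-[5-methoxy-1-(triisopropylsilyl)indol-3-yl]-2,3,5,6-tetramethoxycyclohexa-2,5-dien-1-one | OC1(c2cn([Si](C(C)C)(C(C)C)C(C)C)c3ccc(OC)cc23)C(OC)=C(OC)C(=O)C(OC)=C1OC
F2 | step 6 | 4-[5-methoxy-1-(triisopropylsilyl)indol-3-yl]-2,3,5,6-tetramethoxyphenol | COc1ccc2c(c1)c(cn2[Si](C(C)C)(C(C)C)C(C)C)-c1c(OC)c(OC)c(O)c(OC)c1OC
F3 | step 6 | 4-[5-methoxy-1-(triisopropylsilyl)indol-3-yl]-2,3,5,6-tetramethoxyphenyl trifluoromethanesulfonate | COc1ccc2c(c1)c(cn2[Si](C(C)C)(C(C)C)C(C)C)-c1c(OC)c(OC)c(OS(=O)(=O)C(F)(F)F)c(OC)c1OC
F4 | step 6 | {1-(triisopropylsilyl)-5-[(triisopropylsilyl)oxy]indol-3-yl}zinc chloride | CC(C)[Si](Oc1ccc2c(c1)c([Zn]Cl)cn2[Si](C(C)C)(C(C)C)C(C)C)(C(C)C)C(C)C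
F5 | step 7 | 1,2,3,4,5,6-hexamethoxy-1-[5-methoxy-1-(triisopropylsilyl)indol-3-yl]-4-{1-(triisopropylsilyl)-5-[(triisopropylsilyl)oxy]indol-3-yl}cyclohexa-2,5-diene (cis/trans mixture) | COC1(c2cn([Si](C(C)C)(C(C)C)C(C)C)c3ccc(OC)cc23)C(OC)=C(OC)C(OC)(c2cn([Si](C(C)C)(C(C)C)C(C)C)c3ccc(O[Si](C(C)C)(C(C)C)C(C)C)cc23)C(OC)=C1OC
F0 | step 5 | none | none
A1 | alternative 1 | 1,4-dibromo-2,3,5,6-tetramethoxybenzene | COc1c(OC)c(Br)c(OC)c(OC)c1Br
A2 | alternative 1 | 5-methoxy-3-(4,4,5,5-tetramethyl-1,3,2-dioxaborolan-2-yl)-1-(triisopropylsilyl)-1H-indole | COc1ccc2c(c1)c(cn2[Si](C(C)C)(C(C)C)C(C)C)B1OC(C)(C)C(C)(C)O1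
A3 | alternative 1 | 3-(4-bromo-2,3,5,6-tetramethoxyphenyl)-5-methoxy-1-(triisopropylsilyl)-1H-indole | COc1ccc2c(c1)c(cn2[Si](C(C)C)(C(C)C)C(C)C)-c1c(OC)c(OC)c(Br)c(OC)c1OC
A4 | alternative 2 | 2,5-dichloro-1,4-benzoquinone | O=C1C=C(Cl)C(=O)C=C1Cl
A5 | alternative 2 | 2,5-dichloro-3-(5-methoxy-1H-indol-3-yl)-1,4-benzoquinone | COc1ccc2[nH]cc(C3=C(Cl)C(=O)C=C(Cl)C3=O)c2c1
A6 | alternative 2 | 2-[5-(benzyloxy)-1H-indol-3-yl]-3,6-dihydroxy-5-(5-methoxy-1H-indol-3-yl)-1,4-benzoquinone | COc1ccc2[nH]cc(C3=C(O)C(=O)C(c4c[nH]c5ccc(OCc6ccccc6)cc45)=C(O)C3=O)c2c1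
A7 | alternative 2 | 3-[5-(benzyloxy)-1H-indol-3-yl]-6-(5-methoxy-1H-indol-3-yl)benzene-1,2,4,5-tetrol | COc1ccc2[nH]cc(-c3c(O)c(O)c(-c4c[nH]c5ccc(OCc6ccccc6)cc45)c(O)c3O)c2c1
A8 | alternative 3 | 1,4-bis[(trimethylsilyl)ethynyl]-2,3,5,6-tetramethoxybenzene | COc1c(OC)c(C#C[Si](C)(C)C)c(OC)c(OC)c1C#C[Si](C)(C)C
A9 | alternative 3 | 5-(benzyloxy)-3-{4-[5-methoxy-2-(trimethylsilyl)-1H-indol-3-yl]-2,3,5,6-tetramethoxyphenyl}-2-(trimethylsilyl)-1H-indole | COc1ccc2[nH]c([Si](C)(C)C)c(-c3c(OC)c(OC)c(-c4c([Si](C)(C)C)[nH]c5ccc(OCc6ccccc6)cc45)c(OC)c3OC)c2c1
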